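## Retrosynthetic overview

1. Target 28 ← acetylation of triol 27 ← acid deprotection of 26; the 4β‑methyl of 26 comes from the free CO2H of half‑ester 21 (CO2H → CH2OH → CHO → CH3).
2. Ring A of 21 (C4, C5 and the 1(10)‑alkene) ← Ireland–Claisen ring contraction of δ‑lactone 18; its C‑1 carbinol comes from CBS reduction of enone 16.
3. 16 ← malonate Michael addition to divinyl ketone 14 ← carbonylative Stille coupling of ring‑B alkenyl triflate 13.
4. Ring‑B ketone 11 ← chelation‑controlled MeMgBr addition to diketone 9 ← Mukaiyama–Michael union (C9–C11) of silyl enol ether 7 with vinyl ketone 4 (from D‑mannitol diacetonide).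
5. Ring order: ring B is carried from 2‑methylcyclohexenone 5; ring A is closed last, through the temporary lactone ring of 18.

Assumption: the SMILES is taken literally, i.e. methyl (4R,5R,8R,9S,13S,14R)-14,15-diacetoxy-13-hydroxyhalim-1(10)-en-18-oate (4α‑CO2Me, 4β‑Me, 5α‑H, 8α‑Me, 9α‑Me, 9β‑side chain); halimane numbering is used throughout.

Abbreviation used in names: R* = (3S)-3-[(4R)-2,2-dimethyl-1,3-dioxolan-4-yl]-3-(triethylsilyloxy)butyl (the protected C11–C16 side chain). Full SMILES are in the compound list.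

## Route

Step 1
Reactants: 1 1,2:5,6-di-O-isopropylidene-D-mannitol
Product: 2 (R)-2,2-dimethyl-1,3-dioxolane-4-carbaldehyde (two molecules per molecule of 1)
Conditions: NaIO4, sat. aq NaHCO3, CH2Cl2, rt
Reagents that add atoms: none
Why: Periodate glycol cleavage of the central diol gives the aldehyde and leaves the chiral‑pool centre (future C‑14, R) untouched.

Step 2
Reactants: 2 (R)-2,2-dimethyl-1,3-dioxolane-4-carbaldehyde
Product: 3 1-[(4R)-2,2-dimethyl-1,3-dioxolan-4-yl]prop-2-en-1-ol (carbinol epimers)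
Conditions: CH2=CHMgBr, THF, −78 → 0 °C; then H2O
Reagents that add atoms: vinylmagnesium bromide, C=C[Mg]Br
Why: Grignard addition to the aldehyde; the new carbinol configuration is irrelevant because it is oxidised in the next step.

Step 3
Reactants: 3 1-[(4R)-2,2-dimethyl-1,3-dioxolan-4-yl]prop-2-en-1-ol
Product: 4 1-[(4R)-2,2-dimethyl-1,3-dioxolan-4-yl]prop-2-en-1-one
Conditions: Dess–Martin periodinane, CH2Cl2, 0 °C → rt; used at once
Reagents that add atoms: none
Why: Dess–Martin oxidation under near‑neutral conditions gives the vinyl ketone without epimerising the α‑oxygenated centre.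

Step 4
Reactants: 5 2-methylcyclohex-2-en-1-one
Product: 7 [(3R)-2,3-dimethylcyclohex-1-en-1-yl]oxy(trimethyl)silane, via dimethylaluminium enolate 6 (not isolated)
Conditions: AlMe3 (1.3 equiv), CuTC (2 mol %), chiral phosphoramidite L* (4 mol %, antipode giving 3R), Et2O, −30 °C; then TMSOTf, THF, −30 → 0 °C
Reagents that add atoms: trimethylaluminium, C[Al](C)C; trimethylsilyl triflate, C[Si](C)(C)OS(=O)(=O)C(F)(F)F
Why: Copper‑catalysed asymmetric conjugate addition sets C‑8 (R) by ligand control, and O‑silylation traps the regiodefined enolate.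

Step 5
Reactants: 7 [(3R)-2,3-dimethylcyclohex-1-en-1-yl]oxy(trimethyl)silane; 4 1-[(4R)-2,2-dimethyl-1,3-dioxolan-4-yl]prop-2-en-1-one
Product: 9 (2S,3R)-2-{3-[(4R)-2,2-dimethyl-1,3-dioxolan-4-yl]-3-oxopropyl}-2,3-dimethylcyclohexan-1-one, via trimethylsilyl enol ether adduct 8 (not isolated)
Conditions: TrSbCl6 (5 mol %), CH2Cl2, −78 °C; then aq citric acid (cat.)/THF, 0 °C
Reagents that add atoms: none
Why: Mukaiyama–Michael addition joins the two fragments at C9–C11 and creates quaternary C‑9; the enone approaches anti to the adjacent C‑8 methyl, so the chain is trans to it (9S, 8‑Me/9‑Me cis).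

Step 6
Reactants: 9 (2S,3R)-2-{3-[(4R)-2,2-dimethyl-1,3-dioxolan-4-yl]-3-oxopropyl}-2,3-dimethylcyclohexan-1-one
Product: 10 (2S,3R)-2-{(3S)-3-[(4R)-2,2-dimethyl-1,3-dioxolan-4-yl]-3-hydroxybutyl}-2,3-dimethylcyclohexan-1-one
Conditions: MgBr2·OEt2 (1.2 equiv), CH2Cl2, −78 °C; MeMgBr (1.3 equiv), −78 °C; then H2O
Reagents that add atoms: methylmagnesium bromide, C[Mg]Br
Why: Cram‑chelate Grignard addition: Mg bridges the side‑chain ketone and the α‑dioxolane oxygen and methyl attacks from the H side of C‑14, giving 13S; the ring ketone next to quaternary C‑9 is too hindered to compete at −78 °C.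

Step 7
Reactants: 10 (2S,3R)-2-{(3S)-3-[(4R)-2,2-dimethyl-1,3-dioxolan-4-yl]-3-hydroxybutyl}-2,3-dimethylcyclohexan-1-one
Product: 11 (2S,3R)-2,3-dimethyl-2-R*-cyclohexan-1-one
Conditions: TESOTf, 2,6-lutidine, CH2Cl2, −78 → 0 °C
Reagents that add atoms: triethylsilyl triflate, CC[Si](CC)(CC)OS(=O)(=O)C(F)(F)F
Why: Silylation of the tertiary alcohol with a silyl triflate masks the only acidic OH before the enolate and organometallic steps.

Step 8
Reactants: 11 (2S,3R)-2,3-dimethyl-2-R*-cyclohexan-1-one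
Product: 13 (5R,6S)-5,6-dimethyl-6-R*-cyclohex-1-en-1-yl trifluoromethanesulfonate, via potassium enolate 12 (not isolated)
Conditions: KHMDS, THF, −78 °C; PhNTf2, −78 → 0 °C
Reagents that add atoms: N-phenylbis(trifluoromethanesulfonimide), O=S(=O)(N(c1ccccc1)S(=O)(=O)C(F)(F)F)C(F)(F)F
Why: Enolate O‑triflation; C‑5 is the only enolisable position, so the alkenyl triflate is regiodefined (C10=C5).

Step 9
Reactants: 13 (5R,6S)-5,6-dimethyl-6-R*-cyclohex-1-en-1-yl trifluoromethanesulfonate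
Product: 14 1-[(5R,6S)-5,6-dimethyl-6-R*-cyclohex-1-en-1-yl]prop-2-en-1-one
Conditions: Pd(PPh3)4 (5 mol %), LiCl (3 equiv), CO (3 atm), CH2=CHSnBu3, THF, 55 °C
Reagents that add atoms: carbon monoxide, [C-]#[O+]; tributyl(vinyl)stannane, C=C[Sn](CCCC)(CCCC)CCCC
Why: Carbonylative Stille coupling: CO inserts into the alkenyl–Pd bond before transmetalation, installing C‑1 as a ketone with C‑2/C‑3 as a vinyl group.

Step 10
Reactants: 14 1-[(5R,6S)-5,6-dimethyl-6-R*-cyclohex-1-en-1-yl]prop-2-en-1-one; 15 dimethyl malonate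
Product: 16 dimethyl 2-{3-[(5R,6S)-5,6-dimethyl-6-R*-cyclohex-1-en-1-yl]-3-oxopropyl}propanedioate
Conditions: 15 (2 equiv), K2CO3 (10 mol %), MeOH, 0 °C, short reaction time
Reagents that add atoms: none
Why: Michael addition of malonate to the unsubstituted vinyl terminus (C‑3), which is far more accessible than the ring β‑carbon C‑5; this brings in C‑4, C‑18 and C‑19.

Step 11
Reactants: 16 dimethyl 2-{3-[(5R,6S)-5,6-dimethyl-6-R*-cyclohex-1-en-1-yl]-3-oxopropyl}propanedioate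
Product: 17 dimethyl 2-{(3R)-3-hydroxy-3-[(5R,6S)-5,6-dimethyl-6-R*-cyclohex-1-en-1-yl]propyl}propanedioate
Conditions: (S)-Me-CBS (1 equiv), catecholborane, toluene, −78 → −40 °C; then MeOH, pH 7 buffer
Reagents that add atoms: none
Why: Corey–Bakshi–Shibata reduction; with the 2‑substituted cyclohexenyl as the large group the (S)‑catalyst gives the 1R allylic alcohol under catalyst control.

Step 12
Reactants: 17 dimethyl 2-{(3R)-3-hydroxy-3-[(5R,6S)-5,6-dimethyl-6-R*-cyclohex-1-en-1-yl]propyl}propanedioate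
Product: 18 methyl (6R)-6-[(5R,6S)-5,6-dimethyl-6-R*-cyclohex-1-en-1-yl]-2-oxooxane-3-carboxylate (C-3 epimers)
Conditions: DBU (0.2 equiv), toluene, 60 °C, 4 Å MS
Reagents that add atoms: none
Why: Base‑catalysed intramolecular transesterification closes the six‑membered lactone; the C‑3 epimers converge in the next step through the planar ketene acetal.

Step 13
Reactants: 18 methyl (6R)-6-[(5R,6S)-5,6-dimethyl-6-R*-cyclohex-1-en-1-yl]-2-oxooxane-3-carboxylate
Product: 21 (4R,5R,8R,9S)-halim-1(10)-ene-18,19-dioic acid 18-methyl ester (19-CO2H free; 13-OTES; 14,15-acetonide), via lactone silyl ketene acetal 19 (not isolated), via bicyclic TBS ester 20 (not isolated)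
Conditions: TBSOTf, Et3N, toluene, 0 °C, then 110 °C; then THF/H2O, AcOH (cat.), rt
Reagents that add atoms: none
Why: Ireland–Claisen ring contraction through the boat transition state enforced by the lactone. The C4–C5 bond forms on the face from which the C1–O bond departs, so 1R gives 5α‑H. The carboxyl that was in the lactone ring ends trans to H‑5 (the future 4β‑methyl), leaving CO2Me cis to H‑5, and the alkene moves to C1=C10.

Step 14
Reactants: 21 (4R,5R,8R,9S)-halim-1(10)-ene-18,19-dioic acid 18-methyl ester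
Product: 23 methyl (4R,5R,8R,9S)-19-hydroxyhalim-1(10)-en-18-oate (13-OTES; 14,15-acetonide), via isobutyl carbonic anhydride 22 (not isolated)
Conditions: i-BuOCOCl, N-methylmorpholine, THF, −15 °C; filter; NaBH4, THF/H2O, 0 °C
Reagents that add atoms: none
Why: Mixed carbonic anhydride reduction with NaBH4 reduces only the activated carboxyl and leaves the methyl ester and the alkene alone.

Step 15
Reactants: 23 methyl (4R,5R,8R,9S)-19-hydroxyhalim-1(10)-en-18-oate
Product: 24 methyl (4R,5R,8R,9S)-19-oxohalim-1(10)-en-18-oate (13-OTES; 14,15-acetonide)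
Conditions: Dess–Martin periodinane, CH2Cl2, rt
Reagents that add atoms: none
Why: Dess–Martin oxidation of the neopentyl alcohol gives a non‑enolisable aldehyde.

Step 16
Reactants: 24 methyl (4R,5R,8R,9S)-19-oxohalim-1(10)-en-18-oate
Product: 25 the C-19 N-tosylhydrazone of 24
Conditions: TsNHNH2, EtOH, rt
Reagents that add atoms: p-toluenesulfonyl hydrazide, Cc1ccc(cc1)S(=O)(=O)NN
Why: Condensation of the aldehyde with tosylhydrazide prepares the reductive deoxygenation.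

Step 17
Reactants: 25 the C-19 N-tosylhydrazone of 24
Product: 26 methyl (4R,5R,8R,9S,13S,14R)-14,15-O-isopropylidene-13-(triethylsilyloxy)halim-1(10)-en-18-oate
Conditions: catecholborane, CHCl3, 0 °C → rt; then NaOAc·3H2O, reflux
Reagents that add atoms: none
Why: Kabalka (Caglioti‑type) tosylhydrazone reduction: hydride addition, then loss of sulfinate and N2 from the alkyldiazene gives the methyl group; the hydrazone is not conjugated, so the alkene does not move.

Step 18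
Reactants: 26 methyl (4R,5R,8R,9S,13S,14R)-14,15-O-isopropylidene-13-(triethylsilyloxy)halim-1(10)-en-18-oate
Product: 27 methyl (4R,5R,8R,9S,13S,14R)-13,14,15-trihydroxyhalim-1(10)-en-18-oate
Conditions: 1 M aq HCl/MeOH/THF (1:4:4), rt
Reagents that add atoms: none
Why: Mild acid hydrolysis removes the acetonide and the tertiary TES ether without touching the hindered ester or the trisubstituted alkene.

Step 19
Reactants: 27 methyl (4R,5R,8R,9S,13S,14R)-13,14,15-trihydroxyhalim-1(10)-en-18-oate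
Product: 28 methyl (4R,5R,8R,9S,13S,14R)-14,15-diacetoxy-13-hydroxyhalim-1(10)-en-18-oate (target)
Conditions: Ac2O, pyridine, DMAP (cat.), CH2Cl2, 0 °C → rt
Reagents that add atoms: acetic anhydride, CC(=O)OC(C)=O
Why: Acylation of the primary and secondary hydroxyls; the tertiary 13‑OH is not acetylated under these conditions.

## Compound list

1 | 1,2:5,6-di-O-isopropylidene-D-mannitol | CC1(C)OC[C@@H](O1)[C@@H](O)[C@H](O)[C@H]2COC(C)(C)O2 | starting material
2 | (R)-2,2-dimethyl-1,3-dioxolane-4-carbaldehyde | O=C[C@H]1COC(C)(C)O1 | intermediate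
3 | 1-[(4R)-2,2-dimethyl-1,3-dioxolan-4-yl]prop-2-en-1-ol (carbinol epimers) | C=CC(O)[C@H]1COC(C)(C)O1 | intermediate
4 | 1-[(4R)-2,2-dimethyl-1,3-dioxolan-4-yl]prop-2-en-1-one | C=CC(=O)[C@H]1COC(C)(C)O1 | intermediate
5 | 2-methylcyclohex-2-en-1-one | CC1=CCCCC1=O | starting material
6 | dimethylaluminium (3R)-2,3-dimethylcyclohex-1-en-1-olate | C[C@@H]1CCCC(O[Al](C)C)=C1C | intermediate
7 | [(3R)-2,3-dimethylcyclohex-1-en-1-yl]oxy(trimethyl)silane | C[C@@H]1CCCC(O[Si](C)(C)C)=C1C | intermediate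
8 | trimethylsilyl enol ether (at C13) of diketone 9 | O=C1CCC[C@@H](C)[C@]1(C)CC=C(O[Si](C)(C)C)[C@H]2COC(C)(C)O2 | intermediate
9 | (2S,3R)-2-{3-[(4R)-2,2-dimethyl-1,3-dioxolan-4-yl]-3-oxopropyl}-2,3-dimethylcyclohexan-1-one | O=C1CCC[C@@H](C)[C@]1(C)CCC(=O)[C@H]2COC(C)(C)O2 | intermediate
10 | (2S,3R)-2-{(3S)-3-[(4R)-2,2-dimethyl-1,3-dioxolan-4-yl]-3-hydroxybutyl}-2,3-dimethylcyclohexan-1-one | O=C1CCC[C@@H](C)[C@]1(C)CC[C@](C)(O)[C@H]2COC(C)(C)O2 | intermediate
11 | (2S,3R)-2,3-dimethyl-2-R*-cyclohexan-1-one (triethylsilyl ether of 10) | O=C1CCC[C@@H](C)[C@]1(C)CC[C@](C)(O[Si](CC)(CC)CC)[C@H]2COC(C)(C)O2 | intermediate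
12 | potassium enolate of 11 (C10–O, C10=C5) | [K+].[O-]C1=CCC[C@@H](C)[C@]1(C)CC[C@](C)(O[Si](CC)(CC)CC)[C@H]2COC(C)(C)O2 | intermediate
13 | (5R,6S)-5,6-dimethyl-6-R*-cyclohex-1-en-1-yl trifluoromethanesulfonate | O=S(=O)(OC1=CCC[C@@H](C)[C@]1(C)CC[C@](C)(O[Si](CC)(CC)CC)[C@H]2COC(C)(C)O2)C(F)(F)F | intermediate
14 | 1-[(5R,6S)-5,6-dimethyl-6-R*-cyclohex-1-en-1-yl]prop-2-en-1-one | C=CC(=O)C1=CCC[C@@H](C)[C@]1(C)CC[C@](C)(O[Si](CC)(CC)CC)[C@H]2COC(C)(C)O2 | intermediate
15 | dimethyl malonate | COC(=O)CC(=O)OC | starting material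
16 | dimethyl 2-{3-[(5R,6S)-5,6-dimethyl-6-R*-cyclohex-1-en-1-yl]-3-oxopropyl}propanedioate | COC(=O)C(CCC(=O)C1=CCC[C@@H](C)[C@]1(C)CC[C@](C)(O[Si](CC)(CC)CC)[C@H]2COC(C)(C)O2)C(=O)OC | intermediate
17 | dimethyl 2-{(3R)-3-hydroxy-3-[(5R,6S)-5,6-dimethyl-6-R*-cyclohex-1-en-1-yl]propyl}propanedioate | COC(=O)C(CC[C@@H](O)C1=CCC[C@@H](C)[C@]1(C)CC[C@](C)(O[Si](CC)(CC)CC)[C@H]2COC(C)(C)O2)C(=O)OC | intermediate
18 | methyl (6R)-6-[(5R,6S)-5,6-dimethyl-6-R*-cyclohex-1-en-1-yl]-2-oxooxane-3-carboxylate (C-3 epimers) | COC(=O)C1CC[C@@H](OC1=O)C2=CCC[C@@H](C)[C@]2(C)CC[C@](C)(O[Si](CC)(CC)CC)[C@H]3COC(C)(C)O3 | intermediate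
19 | tert-butyldimethylsilyl ketene acetal of lactone 18 | COC(=O)C1=C(O[Si](C)(C)C(C)(C)C)O[C@H](CC1)C2=CCC[C@@H](C)[C@]2(C)CC[C@](C)(O[Si](CC)(CC)CC)[C@H]3COC(C)(C)O3 | intermediate
20 | 19-(tert-butyldimethylsilyl) 18-methyl (4S,5R,8R,9S)-halim-1(10)-ene-18,19-dioate (13-OTES; 14,15-acetonide) | COC(=O)[C@]1(C(=O)O[Si](C)(C)C(C)(C)C)CCC=C2[C@H]1CC[C@@H](C)[C@]2(C)CC[C@](C)(O[Si](CC)(CC)CC)[C@H]3COC(C)(C)O3 | intermediate
21 | (4R,5R,8R,9S)-halim-1(10)-ene-18,19-dioic acid 18-methyl ester (4α-CO2Me, 4β-CO2H, 5α-H; 13-OTES; 14,15-acetonide) | COC(=O)[C@]1(C(O)=O)CCC=C2[C@H]1CC[C@@H](C)[C@]2(C)CC[C@](C)(O[Si](CC)(CC)CC)[C@H]3COC(C)(C)O3 | intermediate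
22 | isobutyl carbonic anhydride of acid 21 | COC(=O)[C@]1(C(=O)OC(=O)OCC(C)C)CCC=C2[C@H]1CC[C@@H](C)[C@]2(C)CC[C@](C)(O[Si](CC)(CC)CC)[C@H]3COC(C)(C)O3 | intermediate
23 | methyl (4R,5R,8R,9S)-19-hydroxyhalim-1(10)-en-18-oate (13-OTES; 14,15-acetonide) | COC(=O)[C@]1(CO)CCC=C2[C@H]1CC[C@@H](C)[C@]2(C)CC[C@](C)(O[Si](CC)(CC)CC)[C@H]3COC(C)(C)O3 | intermediate
24 | methyl (4R,5R,8R,9S)-19-oxohalim-1(10)-en-18-oate (13-OTES; 14,15-acetonide) | COC(=O)[C@]1(C=O)CCC=C2[C@H]1CC[C@@H](C)[C@]2(C)CC[C@](C)(O[Si](CC)(CC)CC)[C@H]3COC(C)(C)O3 | intermediate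
25 | C-19 N-tosylhydrazone of 24 | COC(=O)[C@]1(C=NNS(=O)(=O)c3ccc(C)cc3)CCC=C2[C@H]1CC[C@@H](C)[C@]2(C)CC[C@](C)(O[Si](CC)(CC)CC)[C@H]4COC(C)(C)O4 | intermediate
26 | methyl (4R,5R,8R,9S,13S,14R)-14,15-O-isopropylidene-13-(triethylsilyloxy)halim-1(10)-en-18-oate | COC(=O)[C@]1(C)CCC=C2[C@H]1CC[C@@H](C)[C@]2(C)CC[C@](C)(O[Si](CC)(CC)CC)[C@H]3COC(C)(C)O3 | intermediate
27 | methyl (4R,5R,8R,9S,13S,14R)-13,14,15-trihydroxyhalim-1(10)-en-18-oate | COC(=O)[C@]1(C)CCC=C2[C@H]1CC[C@@H](C)[C@]2(C)CC[C@](C)(O)[C@H](O)CO | intermediate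
28 | methyl (4R,5R,8R,9S,13S,14R)-14,15-diacetoxy-13-hydroxyhalim-1(10)-en-18-oate | COC(=O)[C@]1(C)CCC=C2[C@H]1CC[C@@H](C)[C@]2(C)CC[C@](C)(O)[C@@H](COC(C)=O)OC(C)=O | target

## Step count and risks

Total steps: 19. Longest linear sequence: 18 (1 → 2 → 3 → 4, then steps 5–19); the branch from 5 is 16 steps.

**Step 6 (chelation‑controlled methyl addition).** If the acetonide oxygen chelates poorly, Felkin addition would give the 13‑epimer, and the ring ketone could compete. The fallback sets out from 7 and comes back at 10; it builds C13/C14 by asymmetric epoxidation instead. Mukaiyama–Michael addition of 7 to methyl vinyl ketone gives (2S,3R)-2,3-dimethyl-2-(3-oxobutyl)cyclohexan-1-one F1. Horner–Wadsworth–Emmons olefination of the unhindered methyl ketone (triethyl phosphonoacetate, NaH) gives ethyl (E)-5-[(1S,6R)-1,6-dimethyl-2-oxocyclohexyl]-3-methylpent-2-enoate F2, the minor Z isomer being removed. Excess DIBAL‑H reduces ester and ring ketone to (E)-5-[(1S,6R)-2-hydroxy-1,6-dimethylcyclohexyl]-3-methylpent-2-en-1-ol F3. Sharpless epoxidation with L‑(+)‑diethyl tartrate gives the (2S,3S)-epoxy alcohol F4. Payne rearrangement with hydroxide opening (aq NaOH, t‑BuOH) inverts C‑14 and gives the (13S,14R)-tetraol F5. 2,2‑Dimethoxypropane/PPTS gives the terminal acetonide F6, and Dess–Martin oxidation of the ring carbinol gives 10.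

**Step 9 (carbonylative Stille coupling, with step 10).** The triflate is flanked by a quaternary carbon, direct non‑carbonylative coupling is possible, and the divinyl ketone may polymerise or undergo a second, intramolecular Michael addition in step 10. The fallback sets out from 13 and comes back at 16. A Nozaki–Hiyama–Kishi coupling (CrCl2, cat. NiCl2, DMF) of 13 with dimethyl 2-(3-oxopropyl)propanedioate F7 (from base‑catalysed Michael addition of 15 to acrolein) gives the allylic alcohol dimethyl 2-{3-hydroxy-3-[(5R,6S)-5,6-dimethyl-6-R*-cyclohex-1-en-1-yl]propyl}propanedioate F8 as a C‑1 epimer mixture. Dess–Martin oxidation then gives 16.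

**Step 13 (Ireland–Claisen ring contraction of a malonate‑type lactone).** The stabilised ketene acetal may rearrange sluggishly, or the half‑ester may decarboxylate on heating. The fallback sets out from 17 and comes back at 23. Methyl chloroformate/pyridine converts 17 into the allylic methyl carbonate F9. Pd(PPh3)4 ionises it, and the tethered malonate attacks the distal allyl terminus C‑5 (intramolecular Tsuji–Trost alkylation, net retention, hence the same 5α‑H) to give the geminal diester dimethyl (5R,8R,9S)-halim-1(10)-ene-18,19-dioate F10. LiOH saponifies the less hindered 4α ester to the half‑acid F11. LiBH4 reduces the remaining 4β ester of its lithium salt to the hydroxy acid F12, and TMSCHN2 esterification gives 23.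

## Further compounds

F1 | step 6 | (2S,3R)-2,3-dimethyl-2-(3-oxobutyl)cyclohexan-1-one | O=C1CCC[C@@H](C)[C@]1(C)CCC(C)=O
F2 | step 6 | ethyl (E)-5-[(1S,6R)-1,6-dimethyl-2-oxocyclohexyl]-3-methylpent-2-enoate | O=C1CCC[C@@H](C)[C@]1(C)CC/C(C)=C/C(=O)OCC
F3 | step 6 | (E)-5-[(1S,6R)-2-hydroxy-1,6-dimethylcyclohexyl]-3-methylpent-2-en-1-ol (ring carbinol epimers) | OC1CCC[C@@H](C)[C@]1(C)CC/C(C)=C/CO
F4 | step 6 | (2S,3S)-epoxy alcohol of F3 | OC1CCC[C@@H](C)[C@]1(C)CC[C@]2(C)O[C@H]2CO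
F5 | step 6 | (13S,14R)-tetraol (ring carbinol, 13-OH, 14-OH, 15-OH) | OC1CCC[C@@H](C)[C@]1(C)CC[C@](C)(O)[C@H](O)CO
F6 | step 6 | 14,15-acetonide of F5 | OC1CCC[C@@H](C)[C@]1(C)CC[C@](C)(O)[C@H]2COC(C)(C)O2
F7 | step 9 | dimethyl 2-(3-oxopropyl)propanedioate | COC(=O)C(CCC=O)C(=O)OC
F8 | step 9 | dimethyl 2-{3-hydroxy-3-[(5R,6S)-5,6-dimethyl-6-R*-cyclohex-1-en-1-yl]propyl}propanedioate (C-1 epimers) | COC(=O)C(CCC(O)C1=CCC[C@@H](C)[C@]1(C)CC[C@](C)(O[Si](CC)(CC)CC)[C@H]2COC(C)(C)O2)C(=O)OC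
F9 | step 13 | methyl carbonate of the (1R)-allylic alcohol 17 | COC(=O)O[C@H](CCC(C(=O)OC)C(=O)OC)C1=CCC[C@@H](C)[C@]1(C)CC[C@](C)(O[Si](CC)(CC)CC)[C@H]2COC(C)(C)O2
F10 | step 13 | dimethyl (5R,8R,9S)-halim-1(10)-ene-18,19-dioate (13-OTES; 14,15-acetonide) | COC(=O)C1(C(=O)OC)CCC=C2[C@H]1CC[C@@H](C)[C@]2(C)CC[C@](C)(O[Si](CC)(CC)CC)[C@H]3COC(C)(C)O3
F11 | step 13 | halim-1(10)-ene-18,19-dioic acid 19-methyl ester (4α-CO2H, 4β-CO2Me) | OC(=O)[C@]1(C(=O)OC)CCC=C2[C@H]1CC[C@@H](C)[C@]2(C)CC[C@](C)(O[Si](CC)(CC)CC)[C@H]3COC(C)(C)O3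
F12 | step 13 | 19-hydroxyhalim-1(10)-en-18-oic acid (4α-CO2H, 4β-CH2OH) | OC(=O)[C@]1(CO)CCC=C2[C@H]1CC[C@@H](C)[C@]2(C)CC[C@](C)(O[Si](CC)(CC)CC)[C@H]3COC(C)(C)O3
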